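## The problem

Lychnopholide 29 is a furanoheliangolide, numbered here as a germacrane. Its ten-membered carbocycle C1–C10 is bridged by an oxygen between C3 and C10, so that C1 (ketone), C2=C3 and C10 form a 3(2H)-furanone cross-conjugated with the Z-alkene C4=C5 (C15 methyl on C4); an α-methylene-γ-butyrolactone (C11=C13, C12=O) is trans-fused at C6–C7, C8 carries the angelate and C10 the C14 methyl. A ten-membered ring holding a planar furanone, a Z-trisubstituted alkene and a trans-fused lactone is strained, so an end-to-end closure would pay the full entropic and transannular price. Of the four stereocentres, C10 (R, quaternary, oxygenated) stands alone and is best bought. C8 (S) lies 1,3 to it across a methylene group and cannot be trusted to follow it, so it needs reagent control. C6 (R) and C7 (R) are contiguous and can be made in one event, with C8 and C10 steering the face through the ring. Several groups forbid rough treatment: the α-methylene lactone is a Michael acceptor, angelate isomerises to tiglate, the lactone acyl group can migrate between O6 and O8, the dienone is open to nucleophiles and Z/E isomerisation, and a carbonyl at C8 beside the finished furanone would put an acidic C9–H next to the C10 oxygen, then a vinylogous carboxylate leaving group. The key step rests on one feature: C6 bears oxygen, is allylic to C4=C5 and vinylogous through C3=C2 to the C1 carbonyl, and its neighbour C7 bears the C11(=C13H2)–C12 unit, which is the product pattern of a [2,3]-Wittig shift of a C6–O–C13 allyl ether.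

## Retrosynthesis

**C8–O acyl bond, 29 ⇒ 26 + 27.** The angelate is removed first, giving alcohol 26 and angelic acid 27. It is the most isomerisation-prone group and would not survive the strong base of the ring-forming step. The forward step must acylate a hindered secondary alcohol without Z/E isomerisation of the ester and without lactone migration to O8.

**Lactone C12 oxidation level, 26 ⇒ 25 ⇒ 22 ⇒ 21.** The lactone 26 is taken back through its O8 silyl ether 25 to the C6,C12 diol 22, and that to carbinol 21, in which C12 is a silyl-protected hydroxymethyl group. Carrying C12 as an ester instead would put an acrylate into the base-mediated steps. The forward steps are one selective desilylation and one oxidative lactonisation; O8 stays blocked so that the 8,12-lactone cannot form.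

**C6–C7, the key cut, 21 ⇒ 20.** Cutting C6–C7 and reconnecting O6 to C13 turns the ten-membered carbinol 21 into the thirteen-membered bis-allylic ether 20. Against a direct closure at C6–C7, C1–C10 or C9–C10, this cut trades a strained ring closure for a ring contraction through a five-centre transition state. It also makes C6, C7 and the C11=C13 methylene in one step. Three measures strengthen it:
- the ether arm on C11 must be trans to C8 (the anti-selective arrangement), and this geometry is built in unambiguously (see below);
- C8 is set by a catalyst, not by C10;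
- a lithium amide at low temperature is used, because a potassium alkoxide of the product (a 3-oxido-1,5-diene) would invite anionic oxy-Cope rearrangement.

**C11–C12, 20 ⇒ 19 ⇒ 18.** The silyl ether 20 comes from alcohol 19, whose hydroxymethyl arm is cut back to alkenyl iodide 18. Introducing C12 by cross-coupling after the ether arm is already in the ring means the two oxygenated arms on C11 never have to be differentiated; bringing in both arms at once would demand that two near-identical primary hydroxyls be told apart. The forward reaction is a hydroxymethylation of a hindered alkenyl iodide with retention of geometry.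

**O6–C13 ether bond, 18 ⇒ 17 ⇒ 16 ⇒ 15.** The macrocycle 18 is opened at the ether to hydroxy bromide 17, which comes from alcohol 15 through bromide 16. An ether closure is preferred to a carbon–carbon macrocyclisation because it creates no stereocentre. The alkoxide is placed on C6 and the bromide on C13 because that order needs only one protecting-group change after the iodide is in place. The forward reaction must beat oligomerisation for a thirteen-membered ring.

**C7=C11 geometry, 15 ⇒ 13 ⇒ 12.** The iodoalkene 15 is traced to the propargylic alcohol 13, and that to its silyl ether 12. A hydroxyl-directed trans-hydrostannation puts tin on the carbon next to CH2OH and hydrogen on C7 from the opposite face, which fixes C8 trans to C13. A reduction with LiAlH4 would give the same pattern but cannot be used beside the furanone.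

**Furanone, 12 ⇒ 11 ⇒ 7 + 9, and 9 ⇒ 8.** Cutting O–C3 of furanone 12 gives the α'-hydroxy ynone 11; cutting C1–C2 gives dioxolanone 7 and the enyne 9, the PMB ether of the Z-enynol 8. The enyne brings C2–C6 and C15 with the Z geometry already in place. The forward steps are a single acetylide addition to an activated ester and a 5-endo cyclisation that must spare the second alkyne.

**C8 stereocentre and C7–C8, 7 ⇒ 6 ⇒ 5 ⇒ 2 + 3, and 2 ⇒ 1.** The silyl ether 7 comes from carbinol 6, which is taken back to ynone 5; C7–C8 is cut to the acid 2 and the propargyl silyl ether 3, and 2 is the acetonide of (R)-citramalic acid 1. An ynone is the best-behaved substrate for catalyst-controlled reduction. It is made and reduced before the furanone exists, so the C9 protons are acidic only while the C10 oxygen is still a ketal oxygen, a far poorer leaving group than the vinylogous carboxylate it becomes in the furanone.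

## Roads not taken

Alternative 1: oxonium ylide ring expansion. The cut is C9–C10 together with O–C10. The precursor is the diazoketone A1, a 3,6-dihydro-2H-pyran whose ring oxygen joins C3 and C7, with the vinyl group C8=C9 on C7 and the diazoketone arm C2–C1(=O)–C10(=N2)–C14 on C3. Cu(acac)2 would turn A1 into a copper carbenoid at C10. The ring oxygen captures it, closing the oxolanone, and the ylide shifts its allyl unit from oxygen to carbon, expanding the six-membered ring to the oxygen-bridged cyclodecadienone A2.
- Merits: the ring, the ether bridge and quaternary C10 arise in one step from the six-membered A1, with no macrocyclic intermediate and no high-dilution step. In this respect it is better than the plan adopted.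
- Weak points: the carbenoid from A1 bears a methyl group and is prone to 1,2-hydride shift, and the [1,2]-shift competes. A2 still lacks the C2=C3 unsaturation, the C8 oxygen and the whole C11–C13 unit, and its C7=C8 alkene would have to be converted regio- and stereoselectively into C8–O and C7–C11.
- Comparison: the adopted plan sets against the elegant ring construction a key-step product, carbinol 21, that already holds every carbon and all four stereocentres.

Alternative 2: titanocene radical cyclisation. The cut is C7–C11. Cp2TiCl (trivalent titanium) would open the C7–C8 epoxide of the propargyl ether A3 to a C7 radical with the C8 oxygen retained; 5-exo-dig addition to the alkyne gives the methyleneoxolane A4.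
- Merits: neutral conditions, the C8 hydroxyl is unveiled in the same step, and there are no silyl manipulations at C12. Its endgame is shorter than the one adopted.
- Weak points: A3 presupposes the ten-membered ring with a defined epoxide, so the central problem is only moved. Reduction of the β-titanoxy radical and elimination, a net deoxygenation of the epoxide, competes with cyclisation. The ring fusion at C7 is set by a radical cyclisation that tends to cis fusion. C12 of A4 must then be oxidised at an allylic ether position beside other allylic sites.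
- Comparison: the adopted plan builds the carbocycle and the C6/C7 pair together and pays for this with four endgame steps.

Alternative 3: photocycloaddition and electrocyclic ring expansion. The cuts are C2–C3 and C4–C5. Irradiation of the cyclooctenone A5, which carries a propynyl ether on the C10 oxygen, would add the enone across the alkyne to give the cyclobutene A6. Thermal conrotatory opening of C2–C5 would then give the ten-membered furanone A7.
- Merits: furanone, ring expansion and the E,Z-diene geometry come from one orbital-symmetry-controlled cascade, and no strong base touches the dienone. On these points it is at least as good as the adopted plan.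
- Weak points: A5 is an eight-membered enone with C6, C7, C8 and C10 already set and a tertiary ynol ether, which is labile to acid and to thermal fragmentation. Cyclooctenones isomerise to the trans form on irradiation. A7 lacks C13, so the lactone must be methylenated through its enolate beside the furanone.
- Comparison: the adopted plan uses only ground-state chemistry of known type up to the ring contraction and sets C6 and C7 in the key step instead of requiring them beforehand.

Key step: step 15

Assumption: (Z)-3-methylpent-2-en-4-yn-1-ol 8, an industrial C6 building block, is taken as purchasable in geometrically pure form.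

## Route

Step 1
Reactants: 1 (R)-citramalic acid
Product: 2 (R)-2-(2,2,4-trimethyl-5-oxo-1,3-dioxolan-4-yl)acetic acid
Conditions: Me2C(OMe)2, TsOH·H2O (cat.), CH2Cl2, rt
Reagents that add atoms: 2,2-dimethoxypropane, COC(C)(C)OC
Why: Acid-catalysed transacetalisation; the α-hydroxy acid closes the five-membered dioxolanone in preference to a six-membered ring through the β-carboxyl, as with malic acid, so the two carboxyls are differentiated in one operation and the C10 stereocentre from the chiral pool is untouched.

Step 2
Reactants: 2 (R)-2-(2,2,4-trimethyl-5-oxo-1,3-dioxolan-4-yl)acetic acid; 3 tert-butyldimethyl(prop-2-yn-1-yloxy)silane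
Product: 5 (R)-5-[5-(tert-butyldimethylsilyloxy)-2-oxopent-3-yn-1-yl]-2,2,5-trimethyl-1,3-dioxolan-4-one, via acid chloride 4 (not isolated)
Conditions: (COCl)2, DMF (cat.), CH2Cl2, 0 °C to rt; evaporate; then 3, PdCl2(PPh3)2 (2 mol %), CuI (4 mol %), Et3N, THF, rt
Reagents that add atoms: none
Why: Acid chloride formation followed by PdCl2(PPh3)2/CuI-catalysed acylation of the terminal alkyne (acyl Sonogashira coupling) forms C7–C8 under conditions mild enough for the dioxolanone, which a lithium acetylide would attack; no stereocentre is involved.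

Step 3
Reactants: 5 (R)-5-[5-(tert-butyldimethylsilyloxy)-2-oxopent-3-yn-1-yl]-2,2,5-trimethyl-1,3-dioxolan-4-one
Product: 6 (R)-5-[(S)-5-(tert-butyldimethylsilyloxy)-2-hydroxypent-3-yn-1-yl]-2,2,5-trimethyl-1,3-dioxolan-4-one
Conditions: Ru(p-cymene)[(S,S)-TsDPEN] (2 mol %), i-PrOH, rt
Reagents that add atoms: none
Why: Noyori asymmetric transfer hydrogenation of an alkynyl ketone; C8 is set by the catalyst, the (S,S)-diamine complex giving the (S)-propargylic alcohol with the alkynyl group in the role usually played by aryl, and the remote C10 centre has little say; the base-free conditions spare the dioxolanone and avoid β-elimination of the C10 oxygen.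

Step 4
Reactants: 6 (R)-5-[(S)-5-(tert-butyldimethylsilyloxy)-2-hydroxypent-3-yn-1-yl]-2,2,5-trimethyl-1,3-dioxolan-4-one
Product: 7 (R)-5-[(S)-2,5-bis(tert-butyldimethylsilyloxy)pent-3-yn-1-yl]-2,2,5-trimethyl-1,3-dioxolan-4-one
Conditions: TBSOTf, 2,6-lutidine, CH2Cl2, −78 °C
Reagents that add atoms: tert-butyldimethylsilyl triflate, CC(C)(C)[Si](C)(C)OS(=O)(=O)C(F)(F)F
Why: Standard silylation of a secondary alcohol with the silyl triflate at low temperature, carried out on the crude alcohol so that the free γ-hydroxyl has no time to translactonise onto the dioxolanone carbonyl.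

Step 5
Reactants: 8 (Z)-3-methylpent-2-en-4-yn-1-ol
Product: 9 1-methoxy-4-{[(Z)-(3-methylpent-2-en-4-yn-1-yl)oxy]methyl}benzene
Conditions: NaH, PMBCl, Bu4NI (cat.), THF, 0 °C to rt
Reagents that add atoms: 4-methoxybenzyl chloride, COc1ccc(CCl)cc1
Why: Williamson ether synthesis; NaH removes only the hydroxyl proton, which is far more acidic than the acetylenic one, and the Z-alkene is not touched.

Step 6
Reactants: 9 1-methoxy-4-{[(Z)-(3-methylpent-2-en-4-yn-1-yl)oxy]methyl}benzene; 7 (R)-5-[(S)-2,5-bis(tert-butyldimethylsilyloxy)pent-3-yn-1-yl]-2,2,5-trimethyl-1,3-dioxolan-4-one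
Product: 11 (2Z,7R,9S)-9,12-bis(tert-butyldimethylsilyloxy)-7-hydroxy-1-(4-methoxybenzyloxy)-3,7-dimethyldodec-2-ene-4,10-diyn-6-one, via lithium acetylide 10 (not isolated)
Conditions: 9 (1.3 equiv), n-BuLi, THF, −78 °C; then 7, −78 °C; AcOH, −78 °C to rt
Reagents that add atoms: none
Why: Acylation of a lithium acetylide by an activated cyclic ester: addition to the dioxolanone carbonyl gives a cyclic hemiketal alkoxide that, like the adducts of lactones, persists at −78 °C and so takes up only one acetylide; on acidic quench it collapses with loss of acetone to the α'-hydroxy ynone, forming C1–C2 with C10 intact.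

Step 7
Reactants: 11 (2Z,7R,9S)-9,12-bis(tert-butyldimethylsilyloxy)-7-hydroxy-1-(4-methoxybenzyloxy)-3,7-dimethyldodec-2-ene-4,10-diyn-6-one
Product: 12 (R)-2-[(S)-2,5-bis(tert-butyldimethylsilyloxy)pent-3-yn-1-yl]-5-[(Z)-4-(4-methoxybenzyloxy)but-2-en-2-yl]-2-methylfuran-3(2H)-one
Conditions: Et2NH, EtOH, rt
Reagents that add atoms: none
Why: Classical amine-mediated 3(2H)-furanone synthesis: Et2NH adds to the ynone at C3 and the tertiary hydroxyl then displaces it (net 5-endo oxa-Michael cyclisation), forming O–C3; without a π-acid the benzylic ether cis to the alkyne and the isolated C7≡C11 alkyne stay out of the reaction, and the Z-alkene is retained.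

Step 8
Reactants: 12 (R)-2-[(S)-2,5-bis(tert-butyldimethylsilyloxy)pent-3-yn-1-yl]-5-[(Z)-4-(4-methoxybenzyloxy)but-2-en-2-yl]-2-methylfuran-3(2H)-one
Product: 13 (R)-2-[(S)-2-(tert-butyldimethylsilyloxy)-5-hydroxypent-3-yn-1-yl]-5-[(Z)-4-(4-methoxybenzyloxy)but-2-en-2-yl]-2-methylfuran-3(2H)-one
Conditions: CSA (0.1 equiv), MeOH/CH2Cl2 (1:1), 0 °C
Reagents that add atoms: none
Why: Acid-catalysed methanolysis distinguishes the unhindered primary silyl ether from the secondary one at C8, which is flanked by the branched chain; the furanone and the PMB ether are stable to catalytic acid at 0 °C.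

Step 9
Reactants: 13 (R)-2-[(S)-2-(tert-butyldimethylsilyloxy)-5-hydroxypent-3-yn-1-yl]-5-[(Z)-4-(4-methoxybenzyloxy)but-2-en-2-yl]-2-methylfuran-3(2H)-one
Product: 15 (R)-2-[(S,Z)-2-(tert-butyldimethylsilyloxy)-5-hydroxy-4-iodopent-3-en-1-yl]-5-[(Z)-4-(4-methoxybenzyloxy)but-2-en-2-yl]-2-methylfuran-3(2H)-one, via alkenylstannane 14 (not isolated)
Conditions: [Cp*RuCl]4 (2.5 mol %), Bu3SnH (1.05 equiv), CH2Cl2, rt; then I2, CH2Cl2, 0 °C, dark
Reagents that add atoms: iodine, II
Why: [Cp*RuCl]4-catalysed trans-hydrostannation directed by the free propargylic hydroxyl: tin goes to C11, the alkyne carbon next to CH2OH, and hydrogen to C7 from the opposite face, so C8 ends up trans to C13; iododestannation proceeds with retention and is far faster than any reaction of iodine with the furanone.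

Step 10
Reactants: 15 (R)-2-[(S,Z)-2-(tert-butyldimethylsilyloxy)-5-hydroxy-4-iodopent-3-en-1-yl]-5-[(Z)-4-(4-methoxybenzyloxy)but-2-en-2-yl]-2-methylfuran-3(2H)-one
Product: 16 (R)-2-[(S,Z)-5-bromo-2-(tert-butyldimethylsilyloxy)-4-iodopent-3-en-1-yl]-5-[(Z)-4-(4-methoxybenzyloxy)but-2-en-2-yl]-2-methylfuran-3(2H)-one
Conditions: CBr4, PPh3, 2,6-lutidine, CH2Cl2, 0 °C
Reagents that add atoms: carbon tetrabromide, BrC(Br)(Br)Br
Why: Appel bromination of a primary allylic alcohol by SN2 displacement at C13; the buffer protects the silyl and benzylic ethers, and the crowded C7 terminus disfavours allylic transposition.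

Step 11
Reactants: 16 (R)-2-[(S,Z)-5-bromo-2-(tert-butyldimethylsilyloxy)-4-iodopent-3-en-1-yl]-5-[(Z)-4-(4-methoxybenzyloxy)but-2-en-2-yl]-2-methylfuran-3(2H)-one
Product: 17 (R)-2-[(S,Z)-5-bromo-2-(tert-butyldimethylsilyloxy)-4-iodopent-3-en-1-yl]-5-[(Z)-4-hydroxybut-2-en-2-yl]-2-methylfuran-3(2H)-one
Conditions: DDQ, CH2Cl2/pH 7 buffer, 0 °C
Reagents that add atoms: none
Why: Oxidative removal of the PMB ether by DDQ under buffered two-phase conditions, which leave the allylic bromide, the alkenyl iodide, the silyl ether and the electron-poor dienone alone.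

Step 12
Reactants: 17 (R)-2-[(S,Z)-5-bromo-2-(tert-butyldimethylsilyloxy)-4-iodopent-3-en-1-yl]-5-[(Z)-4-hydroxybut-2-en-2-yl]-2-methylfuran-3(2H)-one
Product: 18 macrocyclic iodide: thirteen-membered ether ring O–C6–C5=C4(CH3)–C3=C2–C1(=O)–C10(CH3)–C9–C8(OTBS)–C7=C11(I)–C13 with the C3–O–C10 furanone bridge; 4Z; C8 trans to C13 on C7=C11; 8S,10R
Conditions: NaH, Bu4NI (cat.), THF (0.002 M, slow addition of 17), 0 °C to rt
Reagents that add atoms: none
Why: Intramolecular Williamson etherification (13-exo-tet) under high dilution, the established way to thirteen-membered bis-allylic ethers; the Z-alkene, the planar furanone and the trisubstituted iodoalkene leave few rotatable bonds between the C6 alkoxide and the primary allylic bromide at C13, and catalytic iodide speeds the displacement.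

Step 13
Reactants: 18 macrocyclic iodide
Product: 19 macrocyclic alcohol: as 18 with CH2OH (C12) in place of iodine on C11; C8 cis to C12 and trans to C13; 4Z; 8S,10R
Conditions: Bu3SnCH2OH, Pd(PPh3)4 (10 mol %), dioxane, 90 °C
Reagents that add atoms: (tributylstannyl)methanol, OC[Sn](CCCC)(CCCC)CCCC
Why: Stille coupling of the alkenyl iodide with (tributylstannyl)methanol installs C12 with retention of geometry; because the ether arm was fixed trans to C8 in step 9, the new hydroxymethyl arm is necessarily the cis one, so the two oxygenated arms on C11 never need to be told apart.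

Step 14
Reactants: 19 macrocyclic alcohol
Product: 20 macrocyclic C6–O–C13 bis-allylic ether: as 19 with C12 as CH2OSiEt3; 4Z; C8 trans to C13; 8S,10R
Conditions: TESCl, imidazole, CH2Cl2, 0 °C
Reagents that add atoms: chlorotriethylsilane, CC[Si](Cl)(CC)CC
Why: Routine silylation of the primary allylic alcohol; the triethylsilyl group masks the hydroxyl as a non-acidic spectator for the base-mediated rearrangement and can later be removed beside the C8 tert-butyldimethylsilyl ether.

Step 15
Reactants: 20 macrocyclic C6–O–C13 bis-allylic ether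
Product: 21 ten-membered C6 carbinol: carbocycle C1–C10 with the C3–O–C10 furanone, 4Z, C6 OH, C7 bearing C11(=C13H2)CH2OSiEt3, C8 OTBS; 6R,7S,8S,10R (the spatial arrangement of the target; the C7 letter differs only through CIP ranking of the silyl ether)
Conditions: lithium 2,2,6,6-tetramethylpiperidide (from the amine and n-BuLi, 1.5 equiv), THF, −78 °C, then −78 to −20 °C; AcOH, −78 °C
Reagents that add atoms: none
Why: The amide removes a C6 proton, the only one whose carbanion is delocalised linearly through C5=C4 and C3=C2 onto the C1 oxygen, and the lithium trienolate rearranges through the five-centre envelope C6–O–C13–C11=C7, with C6–C7 forming as O–C13 breaks ([2,3]-Wittig rearrangement). The closest known reaction type is the [2,3]-Wittig ring contraction of thirteen-membered bis-allylic ethers to ten-membered carbocycles with vicinal hydroxyl and alkenyl groups; here the carbanion is an extended enolate instead of a simple allyl anion, which has no direct precedent and is why warming above −78 °C is planned. The ten-membered carbocycle closes by ring contraction (13 to 10): the ether holds the two reacting carbons five atoms apart, so no end-to-end macrocyclisation is needed. C6 and C7 are set together; their relative configuration (anti, the trans-lactone pattern) follows from the suprafacial shift across an allyl unit in which C8 is trans to C13. Their absolute sense follows from the face of C7=C11 that the folded macrocycle exposes, biased by the C8 silyloxy group (allylic strain holds C8–H in the alkene plane) and by the C10 quaternary centre locked in the furanone. Site selectivity rests on acidity: C13–H, C15–H and C8–H lead only to allyl anions, C6–H to an extended enolate. The lithium counter-ion and the cold quench keep the product alkoxide from anionic oxy-Cope rearrangement, from oxa-Michael addition to C3 and from [1,2]-shift.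

Step 16
Reactants: 21 ten-membered C6 carbinol
Product: 22 C6,C12 diol: as 21 with C12 as CH2OH; 6R,7S,8S,10R
Conditions: PPTS, MeOH/CH2Cl2, 0 °C
Reagents that add atoms: none
Why: Mild acidic methanolysis removes the primary triethylsilyl ether far faster than the hindered secondary tert-butyldimethylsilyl ether, exposing the C6,C12 diol while C8 stays protected.

Step 17
Reactants: 22 C6,C12 diol
Product: 25 8-O-TBS lactone: the target skeleton with OTBS at C8 (6R,7S,8S,10R), via enal 23 (not isolated), via lactol 24 (not isolated)
Conditions: TEMPO (0.2 equiv), PhI(OAc)2 (2.5 equiv), CH2Cl2, rt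
Reagents that add atoms: none
Why: TEMPO/PhI(OAc)2 oxidative lactonisation of a 1,4-diol: the primary allylic alcohol is oxidised selectively to the enal, the C6 hydroxyl closes the five-membered lactol (5-exo-trig), and a second oxidation gives the α-methylene-γ-butyrolactone; the silyl ether at C8 prevents the competing 8,12-lactone.

Step 18
Reactants: 25 8-O-TBS lactone
Product: 26 8-hydroxy lactone (8-deacyl-lychnopholide; 6R,7R,8S,10R)
Conditions: HF·pyridine, pyridine, THF, 0 °C to rt
Reagents that add atoms: none
Why: Desilylation with buffered HF·pyridine, chosen over basic fluoride so that the α-methylene lactone is not exposed to nucleophiles and the 6,12-lactone does not migrate to O8.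

Step 19
Reactants: 26 8-hydroxy lactone; 27 angelic acid [(Z)-2-methylbut-2-enoic acid]
Product: 29 lychnopholide (6R,7R,8S,10R), via mixed anhydride 28 (not isolated)
Conditions: 27, 2,4,6-Cl3C6H2COCl, Et3N, toluene, rt; then 26, toluene, 70 °C
Reagents that add atoms: none
Why: Esterification through the 2,4,6-trichlorobenzoyl mixed anhydride (Yamaguchi type) without a nucleophilic amine catalyst, the standard precaution against Z to E isomerisation of angelate to tiglate; the alcohol attacks the less hindered angeloyl carbonyl, and the short exposure to Et3N limits lactone migration.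

## Compound list

1 | (R)-citramalic acid | C[C@@](O)(CC(=O)O)C(=O)O | starting material
2 | (R)-2-(2,2,4-trimethyl-5-oxo-1,3-dioxolan-4-yl)acetic acid | CC1(C)OC(=O)[C@@](C)(CC(=O)O)O1 | intermediate
3 | tert-butyldimethyl(prop-2-yn-1-yloxy)silane | C#CCO[Si](C)(C)C(C)(C)C | starting material
4 | (R)-2-(2,2,4-trimethyl-5-oxo-1,3-dioxolan-4-yl)acetyl chloride (not isolated) | CC1(C)OC(=O)[C@@](C)(CC(=O)Cl)O1 | intermediate
5 | (R)-5-[5-(tert-butyldimethylsilyloxy)-2-oxopent-3-yn-1-yl]-2,2,5-trimethyl-1,3-dioxolan-4-one | CC1(C)OC(=O)[C@@](C)(CC(=O)C#CCO[Si](C)(C)C(C)(C)C)O1 | intermediate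
6 | (R)-5-[(S)-5-(tert-butyldimethylsilyloxy)-2-hydroxypent-3-yn-1-yl]-2,2,5-trimethyl-1,3-dioxolan-4-one | CC1(C)OC(=O)[C@@](C)(C[C@H](O)C#CCO[Si](C)(C)C(C)(C)C)O1 | intermediate
7 | (R)-5-[(S)-2,5-bis(tert-butyldimethylsilyloxy)pent-3-yn-1-yl]-2,2,5-trimethyl-1,3-dioxolan-4-one | CC1(C)OC(=O)[C@@](C)(C[C@H](O[Si](C)(C)C(C)(C)C)C#CCO[Si](C)(C)C(C)(C)C)O1 | intermediate
8 | (Z)-3-methylpent-2-en-4-yn-1-ol | C#C/C(C)=C\CO | starting material
9 | 1-methoxy-4-{[(Z)-(3-methylpent-2-en-4-yn-1-yl)oxy]methyl}benzene | C#C/C(C)=C\COCc1ccc(OC)cc1 | intermediate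
10 | lithium acetylide of 9 (not isolated) | [Li]C#C/C(C)=C\COCc1ccc(OC)cc1 | intermediate
11 | (2Z,7R,9S)-9,12-bis(tert-butyldimethylsilyloxy)-7-hydroxy-1-(4-methoxybenzyloxy)-3,7-dimethyldodec-2-ene-4,10-diyn-6-one | COc1ccc(COC/C=C(/C)C#CC(=O)[C@](C)(O)C[C@H](O[Si](C)(C)C(C)(C)C)C#CCO[Si](C)(C)C(C)(C)C)cc1 | intermediate
12 | (R)-2-[(S)-2,5-bis(tert-butyldimethylsilyloxy)pent-3-yn-1-yl]-5-[(Z)-4-(4-methoxybenzyloxy)but-2-en-2-yl]-2-methylfuran-3(2H)-one | COc1ccc(COC/C=C(/C)C2=CC(=O)[C@@](C)(C[C@H](O[Si](C)(C)C(C)(C)C)C#CCO[Si](C)(C)C(C)(C)C)O2)cc1 | intermediate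
13 | (R)-2-[(S)-2-(tert-butyldimethylsilyloxy)-5-hydroxypent-3-yn-1-yl]-5-[(Z)-4-(4-methoxybenzyloxy)but-2-en-2-yl]-2-methylfuran-3(2H)-one | COc1ccc(COC/C=C(/C)C2=CC(=O)[C@@](C)(C[C@H](O[Si](C)(C)C(C)(C)C)C#CCO)O2)cc1 | intermediate
14 | (R)-2-[(S,Z)-2-(tert-butyldimethylsilyloxy)-5-hydroxy-4-(tributylstannyl)pent-3-en-1-yl]-5-[(Z)-4-(4-methoxybenzyloxy)but-2-en-2-yl]-2-methylfuran-3(2H)-one (not isolated) | COc1ccc(COC/C=C(/C)C2=CC(=O)[C@@](C)(C[C@H](O[Si](C)(C)C(C)(C)C)/C=C(/CO)[Sn](CCCC)(CCCC)CCCC)O2)cc1 | intermediate
15 | (R)-2-[(S,Z)-2-(tert-butyldimethylsilyloxy)-5-hydroxy-4-iodopent-3-en-1-yl]-5-[(Z)-4-(4-methoxybenzyloxy)but-2-en-2-yl]-2-methylfuran-3(2H)-one | COc1ccc(COC/C=C(/C)C2=CC(=O)[C@@](C)(C[C@H](O[Si](C)(C)C(C)(C)C)/C=C(I)/CO)O2)cc1 | intermediate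
16 | (R)-2-[(S,Z)-5-bromo-2-(tert-butyldimethylsilyloxy)-4-iodopent-3-en-1-yl]-5-[(Z)-4-(4-methoxybenzyloxy)but-2-en-2-yl]-2-methylfuran-3(2H)-one | COc1ccc(COC/C=C(/C)C2=CC(=O)[C@@](C)(C[C@H](O[Si](C)(C)C(C)(C)C)/C=C(I)/CBr)O2)cc1 | intermediate
17 | (R)-2-[(S,Z)-5-bromo-2-(tert-butyldimethylsilyloxy)-4-iodopent-3-en-1-yl]-5-[(Z)-4-hydroxybut-2-en-2-yl]-2-methylfuran-3(2H)-one | OC/C=C(/C)C2=CC(=O)[C@@](C)(C[C@H](O[Si](C)(C)C(C)(C)C)/C=C(I)/CBr)O2 | intermediate
18 | macrocyclic iodide: thirteen-membered C6–O–C13 ether with C3–O–C10 furanone bridge, 4Z, C11 iodide, C8 trans to C13, C8 OTBS, 8S,10R | O1C/C=C(/C)C3=CC(=O)[C@@](C)(C[C@H](O[Si](C)(C)C(C)(C)C)/C=C(I)/C1)O3 | intermediate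
19 | macrocyclic alcohol: as 18 with CH2OH (C12) on C11 | O1C/C=C(/C)C3=CC(=O)[C@@](C)(C[C@H](O[Si](C)(C)C(C)(C)C)/C=C(CO)/C1)O3 | intermediate
20 | macrocyclic C6–O–C13 bis-allylic ether with C12 OSiEt3 and C8 OTBS (precursor of the key step) | O1C/C=C(/C)C3=CC(=O)[C@@](C)(C[C@H](O[Si](C)(C)C(C)(C)C)/C=C(CO[Si](CC)(CC)CC)/C1)O3 | intermediate
21 | ten-membered C6 carbinol with C11 methylene, C12 OSiEt3, C8 OTBS (6R,7S,8S,10R; product of the key step) | O[C@@H]2/C=C(/C)C3=CC(=O)[C@@](C)(C[C@H](O[Si](C)(C)C(C)(C)C)[C@H]2C(=C)CO[Si](CC)(CC)CC)O3 | intermediate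
22 | C6,C12 diol with C8 OTBS (6R,7S,8S,10R) | O[C@@H]2/C=C(/C)C3=CC(=O)[C@@](C)(C[C@H](O[Si](C)(C)C(C)(C)C)[C@H]2C(=C)CO)O3 | intermediate
23 | C12 enal of 22 (not isolated) | O[C@@H]2/C=C(/C)C3=CC(=O)[C@@](C)(C[C@H](O[Si](C)(C)C(C)(C)C)[C@H]2C(=C)C=O)O3 | intermediate
24 | C12 lactol, both anomers (not isolated) | C=C1C(O)O[C@@H]2/C=C(/C)C3=CC(=O)[C@@](C)(C[C@H](O[Si](C)(C)C(C)(C)C)[C@@H]12)O3 | intermediate
25 | 8-O-(tert-butyldimethylsilyl)-8-deacyl-lychnopholide (6R,7S,8S,10R) | C=C1C(=O)O[C@@H]2/C=C(/C)C3=CC(=O)[C@@](C)(C[C@H](O[Si](C)(C)C(C)(C)C)[C@@H]12)O3 | intermediate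
26 | 8-deacyl-lychnopholide (6R,7R,8S,10R) | C=C1C(=O)O[C@@H]2/C=C(/C)C3=CC(=O)[C@@](C)(C[C@H](O)[C@@H]12)O3 | intermediate
27 | angelic acid, (Z)-2-methylbut-2-enoic acid | C/C=C(/C)C(=O)O | starting material
28 | angelic 2,4,6-trichlorobenzoic anhydride (not isolated) | C/C=C(/C)C(=O)OC(=O)c1c(Cl)cc(Cl)cc1Cl | intermediate
29 | lychnopholide (6R,7R,8S,10R) | C=C1C(=O)O[C@@H]2/C=C(/C)C3=CC(=O)[C@@](C)(C[C@H](OC(=O)/C(C)=C\C)[C@@H]12)O3 | target

## Step count and risks

Total: 19 steps. Longest linear sequence: 18 steps from (R)-citramalic acid (steps 1–4 and 6–19); step 5 prepares the enyne fragment.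

**Step 15 (key step).** The C6 carbanion is the remote terminus of an extended enolate, a variant of the [2,3]-Wittig ring contraction without direct precedent. The delocalised anion may be too poor a nucleophile at C6 to attack the unactivated C7=C11 alkene at low temperature. On warming, [1,2]-shift, anionic oxy-Cope rearrangement of the product alkoxide, or poor facial discrimination in the folded macrocycle may take over. The fallback leaves the ring contraction and closes C6–C7 directly, setting out from 17 and returning at 25. Oxidation of 17 with MnO2 (CH2Cl2, dark) should give the Z-configured C6 aldehyde F1. CrCl2 in THF at high dilution (divalent chromium inserts into the allylic C13–Br bond only; the alkenyl iodide would need NiCl2 as co-catalyst and is left) should effect an intramolecular Nozaki–Hiyama allylation through C7, giving the ten-membered iodovinyl carbinol F2. Carbonylative lactonisation of F2 (Pd(PPh3)4, CO, Et3N, MeCN, 60 °C) closes the α-methylene lactone and rejoins the route at 25. The anti selectivity of the allylation in this ring is not assured.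

**Step 12.** Oligomerisation may outrun the thirteen-membered closure, and the C6 alkoxide, held cis to the furanone, may add reversibly to C3 or act as a base toward the allylic bromide instead of displacing it. The fallback reverses the polarity so that the nucleophile is the C13 alkoxide, remote from the furanone, and the electrophile the more reactive C6 bromide. It sets out from 15 and returns at 18. Silylation of 15 (TESCl, imidazole) gives the C13 triethylsilyl ether F3. DDQ frees the C6 alcohol F4. Buffered Appel bromination gives the C6 bromide F5. HF·pyridine removes the triethylsilyl group to give the hydroxy bromide F6, and NaH at high dilution closes the same ether bond to 18.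

**Step 6.** The hemiketal alkoxide may collapse before the quench, so that a second acetylide adds to the liberated ynone, or attack at the carbonyl next to the quaternary carbon may be too slow. The fallback sets out from 7 and returns at 11. Aminolysis with Me(MeO)NH·HCl and i-PrMgCl (THF, −20 °C) opens the dioxolanone to the α-hydroxy Weinreb amide F7, whose chelated adduct with lithium acetylide 10 (3 equiv, −78 to 0 °C) cannot over-add and gives 11 on work-up.

**Step 9.** Bu3SnH may engage the cross-conjugated dienone (conjugate reduction, Z/E isomerisation) in competition with the alkyne, or iodine may attack C2 of the furanone. The fallback moves the operation to a stage without the furanone, setting out from 7 and returning at 15. Selective primary desilylation of 7 (HF·pyridine, pyridine, THF, 0 °C) gives the propargylic alcohol F8. The same hydrostannation gives the alkenylstannane F9, taken on without isolation, and iodination gives the iodo alcohol F10. Addition of lithium acetylide 10 (2.5 equiv, −78 °C, AcOH quench) gives the hydroxy ynone F11, and Et2NH in EtOH closes the furanone to 15.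

**Step 13.** Transmetalation at the hindered internal alkenyl iodide may be slow, leaving protodeiodination and decomposition of the hydroxymethyl stannane as the main processes. The fallback introduces C12 as a formyl group, setting out from 18 and returning at 19. Reductive carbonylation (Pd(PPh3)4, CO, slow addition of Bu3SnH, THF, 50 °C) should give the enal F12. Luche reduction (NaBH4, CeCl3·7H2O, MeOH, −78 °C) reduces the aldehyde in preference to the vinylogous-ester carbonyl of the furanone and gives 19.

## Further compounds

F1 | step 15 | (R)-2-[(S,Z)-5-bromo-2-(tert-butyldimethylsilyloxy)-4-iodopent-3-en-1-yl]-2-methyl-5-[(Z)-4-oxobut-2-en-2-yl]furan-3(2H)-one | O=C/C=C(/C)C2=CC(=O)[C@@](C)(C[C@H](O[Si](C)(C)C(C)(C)C)/C=C(I)/CBr)O2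
F2 | step 15 | ten-membered C6 carbinol with a 1-iodovinyl group on C7 and C8 OTBS (configuration as in 21) | O[C@@H]2/C=C(/C)C3=CC(=O)[C@@](C)(C[C@H](O[Si](C)(C)C(C)(C)C)[C@H]2C(I)=C)O3
F3 | step 12 | C13 triethylsilyl ether of 15 | COc1ccc(COC/C=C(/C)C2=CC(=O)[C@@](C)(C[C@H](O[Si](C)(C)C(C)(C)C)/C=C(I)/CO[Si](CC)(CC)CC)O2)cc1
F4 | step 12 | C6 alcohol with C13 OSiEt3 | OC/C=C(/C)C2=CC(=O)[C@@](C)(C[C@H](O[Si](C)(C)C(C)(C)C)/C=C(I)/CO[Si](CC)(CC)CC)O2
F5 | step 12 | C6 bromide with C13 OSiEt3 | BrC/C=C(/C)C2=CC(=O)[C@@](C)(C[C@H](O[Si](C)(C)C(C)(C)C)/C=C(I)/CO[Si](CC)(CC)CC)O2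
F6 | step 12 | C6 bromide with free C13 hydroxyl | BrC/C=C(/C)C2=CC(=O)[C@@](C)(C[C@H](O[Si](C)(C)C(C)(C)C)/C=C(I)/CO)O2
F7 | step 6 | (2R,4S)-4,7-bis(tert-butyldimethylsilyloxy)-2-hydroxy-N-methoxy-N,2-dimethylhept-5-ynamide | CON(C)C(=O)[C@](C)(O)C[C@H](O[Si](C)(C)C(C)(C)C)C#CCO[Si](C)(C)C(C)(C)C
F8 | step 9 | (R)-5-[(S)-2-(tert-butyldimethylsilyloxy)-5-hydroxypent-3-yn-1-yl]-2,2,5-trimethyl-1,3-dioxolan-4-one | CC1(C)OC(=O)[C@@](C)(C[C@H](O[Si](C)(C)C(C)(C)C)C#CCO)O1
F9 | step 9 | (R)-5-[(S,Z)-2-(tert-butyldimethylsilyloxy)-5-hydroxy-4-(tributylstannyl)pent-3-en-1-yl]-2,2,5-trimethyl-1,3-dioxolan-4-one | CC1(C)OC(=O)[C@@](C)(C[C@H](O[Si](C)(C)C(C)(C)C)/C=C(/CO)[Sn](CCCC)(CCCC)CCCC)O1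
F10 | step 9 | (R)-5-[(S,Z)-2-(tert-butyldimethylsilyloxy)-5-hydroxy-4-iodopent-3-en-1-yl]-2,2,5-trimethyl-1,3-dioxolan-4-one | CC1(C)OC(=O)[C@@](C)(C[C@H](O[Si](C)(C)C(C)(C)C)/C=C(I)/CO)O1
F11 | step 9 | (2Z,7R,9S,10Z)-9-(tert-butyldimethylsilyloxy)-7,12-dihydroxy-11-iodo-1-(4-methoxybenzyloxy)-3,7-dimethyldodeca-2,10-dien-4-yn-6-one | COc1ccc(COC/C=C(/C)C#CC(=O)[C@](C)(O)C[C@H](O[Si](C)(C)C(C)(C)C)/C=C(I)/CO)cc1
F12 | step 13 | macrocyclic enal: as 18 with CHO (C12) in place of iodine on C11 | O1C/C=C(/C)C3=CC(=O)[C@@](C)(C[C@H](O[Si](C)(C)C(C)(C)C)/C=C(C=O)/C1)O3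
A1 | alternative 1 | 3-diazo-1-[2,6-cis-5,6-trans-5-(tert-butyldimethylsilyloxy)-3-methyl-6-vinyl-5,6-dihydro-2H-pyran-2-yl]butan-2-one | CC(C)(C)[Si](C)(C)O[C@@H]1C=C(C)[C@@H](CC(=O)C(C)=[N+]=[N-])O[C@H]1C=C
A2 | alternative 1 | oxygen-bridged cyclodecadienone with quaternary C10 and C6 OTBS | C[Si](C)(C(C)(C)C)O[C@@H]2/C=C(/C)[C@H]3CC(=O)[C@@](C)(C/C=C\2)O3
A3 | alternative 2 | ten-membered furanone core with trans C7–C8 epoxide and C6 O-propargyl ether | C#CCO[C@@H]2/C=C(/C)C3=CC(=O)[C@@](C)(C[C@@H]4O[C@H]42)O3
A4 | alternative 2 | 3-methyleneoxolane-fused core with free C8 hydroxyl | C=C1CO[C@@H]2/C=C(/C)C3=CC(=O)[C@@](C)(C[C@H](O)[C@@H]12)O3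
A5 | alternative 3 | lactone-fused cyclooct-2-enone with C8 OTBS and a prop-1-ynyl ether on the C10 oxygen | CC#CO[C@]1(C)C[C@H](O[Si](C)(C)C(C)(C)C)[C@H]2CC(=O)O[C@@H]2/C=C\C1=O
A6 | alternative 3 | cyclobutene photoadduct (C2–C3 and C4–C5 formed; the two new ring-fusion centres C2 and C5 left open) | CC1=C2O[C@]3(C)C[C@H](O[Si](C)(C)C(C)(C)C)[C@H]4CC(=O)O[C@@H]4C1C2C3=O
A7 | alternative 3 | 8-O-silyl furanoheliangolide core without the C13 methylene | C1C(=O)O[C@@H]2/C=C(/C)C3=CC(=O)[C@@](C)(C[C@H](O[Si](C)(C)C(C)(C)C)[C@@H]12)O3
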